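The route rests on cutting the bond between C2 of the 1,4-dioxane ring and C1 of the syringyl ring. C2 also carries ring oxygen O1, so one oxidation level higher it is an anomeric carbon. Syringyl C1 lies para to the free phenol, the ipso site of an electron-rich aryltrifluoroborate. The key step ionises an unprotected, enantiopure 2-hydroxy-1,4-benzodioxane, a lactol that already holds C3, its CH2OH group and the formyl-bearing benzo ring. It moves the aryl group from boron to C2, trans to the C3 substituent, in one operation. C3 is set earlier by a palladium-catalysed asymmetric allylic etherification, and a Wittig olefination adds the enal last.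

Key step: step 4

Assumption: the (S,S) enantiomer of the DACH-naphthyl ligand, (1S,2S)-N,N'-bis[2-(diphenylphosphanyl)-1-naphthoyl]cyclohexane-1,2-diamine, is taken to give the R-configured allyl aryl ether in step 1. If the sense of induction is the opposite, the equally available (R,R) ligand is used and nothing else changes.

Step 1
Reactants: 1 3,4-dihydroxy-5-methoxybenzaldehyde (5-hydroxyvanillin); 2 (±)-2-vinyloxirane (butadiene monoepoxide)
Product: 3 3-hydroxy-4-{[(2R)-1-hydroxybut-3-en-2-yl]oxy}-5-methoxybenzaldehyde
Conditions: Pd2(dba)3·CHCl3 (1 mol %), (S,S)-DACH-naphthyl ligand (3 mol %), CH2Cl2, 0 °C to rt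
Reagents that add atoms: none
Why: Tsuji–Trost asymmetric allylic etherification run as a dynamic kinetic asymmetric transformation: zerovalent palladium opens both enantiomers of 2 to rapidly interconverting pi-allyl alkoxide complexes, the alkoxide deprotonates the more acidic 4-OH of 1 (para to the formyl group) and guides that phenoxide by hydrogen bonding to the internal allyl terminus, where the chiral ligand pocket should set the R configuration of the new C–O stereocentre.

Step 2
Reactants: 3 3-hydroxy-4-{[(2R)-1-hydroxybut-3-en-2-yl]oxy}-5-methoxybenzaldehyde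
Product: 5 (3S)-2-hydroxy-3-(hydroxymethyl)-5-methoxy-2,3-dihydro-1,4-benzodioxine-7-carbaldehyde (lactol, mixture at C2, used crude), via open-chain aldehyde 4 (not isolated)
Conditions: O3, CH2Cl2/MeOH, −78 °C; then Me2S, −78 °C to rt
Reagents that add atoms: ozone, [O-][O+]=O
Why: Criegee ozonolysis with reductive work-up: ozone should cleave the isolated terminal alkene much faster than it attacks the formyl-deactivated arene, and aldehyde 4 closes at once on the neighbouring phenol to the six-membered lactol, so the alpha-aryloxy stereocentre (now C3, called S only because the CIP priorities change) never meets base.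

Step 3
Reactants: 6 2,6-dimethoxyphenol (syringol)
Product: 8 potassium trifluoro(4-hydroxy-3,5-dimethoxyphenyl)borate, via O,C-bis(pinacolboryl)syringol 7 (not isolated)
Conditions: HBpin (2.5 equiv), [Ir(OMe)(cod)]2 (1.5 mol %), dtbpy (3 mol %), THF, 70 °C; then aq KHF2, MeOH, rt
Reagents that add atoms: pinacolborane, CC1(C)OBOC1(C)C; potassium hydrogen difluoride, [K+].F.[F-]
Why: Iridium-catalysed, sterically controlled C–H borylation: the phenol is masked in the flask as its O-Bpin ether, C4–H is the only C–H bond without an ortho substituent, and KHF2 then converts the C–Bpin group into the trifluoroborate and frees the phenol, with no stereocentre formed.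

Step 4
Reactants: 5 (3S)-2-hydroxy-3-(hydroxymethyl)-5-methoxy-2,3-dihydro-1,4-benzodioxine-7-carbaldehyde; 8 potassium trifluoro(4-hydroxy-3,5-dimethoxyphenyl)borate
Product: 11 (2S,3S)-2-(4-hydroxy-3,5-dimethoxyphenyl)-3-(hydroxymethyl)-5-methoxy-2,3-dihydro-1,4-benzodioxine-7-carbaldehyde, via aryldifluoroborane 9 (not isolated), via oxocarbenium ion 10 (not isolated)
Conditions: 8 (1.5 equiv), BF3·OEt2 (3 equiv), MeCN, −30 °C to 0 °C; aqueous work-up
Reagents that add atoms: none
Why: BF3·OEt2 abstracts fluoride from 8 to give aryldifluoroborane 9 and, together with 9, ionises the anomeric OH of lactol 5 to the O1-stabilised oxocarbenium ion 10; a tetracoordinate arylborate (8 itself or the hydroxydifluoroborate formed from 9) then hands its aryl group to C2 through the ipso carbon. The closest known reaction type is the BF3-promoted coupling of potassium organotrifluoroborates with acetals and glycosyl donors, that is a C-aryl glycosylation. The productive path closes no ring, because the dioxane ring is carried in by the lactol; only if C2–O1 ionises again does the ring re-form, by 6-exo-trig attack of the O1 phenol on the para-quinone methide cation. The new stereocentre C2 is controlled by C3: the aryl group should enter the flattened cation anti to the CH2OH group, and the reversible C2–O1 ionisation that the para-hydroxy group allows should drain any cis isomer into the diequatorial trans (2S,3S) product. Site selectivity on the arene is fixed by the C–B bond, which overrides the methoxy-activated C–H positions that free syringol would offer to an electrophile. Chemoselectivity over the aryl aldehyde rests on the easier ionisation of the lactol and on the low electrophilicity of a trioxygenated benzaldehyde, and C3 keeps its configuration as long as arylation outruns loss of H3 from 10, which the low temperature favours.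

Step 5
Reactants: 11 (2S,3S)-2-(4-hydroxy-3,5-dimethoxyphenyl)-3-(hydroxymethyl)-5-methoxy-2,3-dihydro-1,4-benzodioxine-7-carbaldehyde; 12 (triphenylphosphoranylidene)acetaldehyde
Product: 13 bilagrewin, (2E)-3-[(2S,3S)-2-(4-hydroxy-3,5-dimethoxyphenyl)-3-(hydroxymethyl)-5-methoxy-2,3-dihydro-1,4-benzodioxin-7-yl]prop-2-enal
Conditions: 12 (1.2 equiv), toluene, 80 °C
Reagents that add atoms: none
Why: Wittig olefination with a stabilised formylmethylene ylide, which should give the E-enal, needs no added base and therefore leaves the phenol, the primary alcohol and both dioxane stereocentres untouched.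

Compound list
1 | 3,4-dihydroxy-5-methoxybenzaldehyde | COc1cc(C=O)cc(O)c1O | starting material
2 | (±)-2-vinyloxirane | C=CC1CO1 | starting material
3 | 3-hydroxy-4-{[(2R)-1-hydroxybut-3-en-2-yl]oxy}-5-methoxybenzaldehyde | COc1cc(C=O)cc(O)c1O[C@H](C=C)CO | intermediate
4 | (2S)-2-(4-formyl-2-hydroxy-6-methoxyphenoxy)-3-hydroxypropanal (not isolated) | COc1cc(C=O)cc(O)c1O[C@H](C=O)CO | intermediate
5 | (3S)-2-hydroxy-3-(hydroxymethyl)-5-methoxy-2,3-dihydro-1,4-benzodioxine-7-carbaldehyde | OC1Oc2cc(C=O)cc(OC)c2O[C@H]1CO | intermediate
6 | 2,6-dimethoxyphenol | COc1cccc(OC)c1O | starting material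
7 | 2-[2,6-dimethoxy-4-(4,4,5,5-tetramethyl-1,3,2-dioxaborolan-2-yl)phenoxy]-4,4,5,5-tetramethyl-1,3,2-dioxaborolane (not isolated) | COc1cc(B2OC(C)(C)C(C)(C)O2)cc(OC)c1OB1OC(C)(C)C(C)(C)O1 | intermediate
8 | potassium trifluoro(4-hydroxy-3,5-dimethoxyphenyl)borate | [K+].COc1cc([B-](F)(F)F)cc(OC)c1O | intermediate
9 | difluoro(4-hydroxy-3,5-dimethoxyphenyl)borane (not isolated) | COc1cc(B(F)F)cc(OC)c1O | intermediate
10 | (3S)-7-formyl-3-(hydroxymethyl)-5-methoxy-3H-1,4-benzodioxin-1-ium, oxocarbenium ion (not isolated) | C1=[O+]c2cc(C=O)cc(OC)c2O[C@H]1CO | intermediate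
11 | (2S,3S)-2-(4-hydroxy-3,5-dimethoxyphenyl)-3-(hydroxymethyl)-5-methoxy-2,3-dihydro-1,4-benzodioxine-7-carbaldehyde | COc1cc([C@@H]2Oc3cc(C=O)cc(OC)c3O[C@H]2CO)cc(OC)c1O | intermediate
12 | (triphenylphosphoranylidene)acetaldehyde | O=CC=P(c1ccccc1)(c1ccccc1)c1ccccc1 | starting material
13 | bilagrewin | COc1cc([C@@H]2Oc3cc(/C=C/C=O)cc(OC)c3O[C@H]2CO)cc(OC)c1O | target

Total step count: 5. Longest linear sequence: 4 (steps 1, 2, 4, 5).

Steps most likely to fail

Step 4.
- **What may go wrong:**
  - The electron-rich arylborate may be protodeboronated by the acid released.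
  - The aryl group may be delivered from the CH2OH face after B–O binding, giving poor facial selectivity.
  - Proton loss from the oxocarbenium ion may erode the configuration at C3.
  - Arylation may compete at the aryl aldehyde.
- **Fallback (sets out from 3, returns at 11):** the C–C bond is made by carbonyl addition of an aryllithium, and the ring is closed afterwards through the para-quinone methide. The formyl group of 3 is masked with 2,2-dimethylpropane-1,3-diol (PPTS, toluene, reflux, water separator) as the 5,5-dimethyl-1,3-dioxane acetal F1. Ozonolysis as in step 2 gives the acetal lactol F2. Commercial 4-bromo-2,6-dimethoxyphenol is protected with MOMCl and i-Pr2NEt as the MOM ether F3, which is lithiated with n-BuLi (THF, −78 °C) to the aryllithium F4. An excess of F4 adds to the open aldehyde form of F2 to give the 1-aryl-2-aryloxypropane-1,3-diol F5 as a mixture at the carbinol carbon. Aqueous HCl in THF then removes the MOM and acetal groups, ionises the benzylic alcohol and closes the dioxane ring by 6-exo-trig attack of the phenol. This should give trans 11 under thermodynamic control.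

Step 1.
- **What may go wrong:**
  - The phenoxide may attack the terminal allyl carbon.
  - The 3-OH may be alkylated instead of the hindered 4-OH.
  - Zerovalent palladium may re-ionise the electron-poor aryl ether, with isomerisation and erosion of enantiopurity.
- **Fallback (sets out from 1, returns at 3):** the stereocentre is taken from the chiral pool and transferred by SN2 inversion. Commercial (S)-but-3-ene-1,2-diol is silylated at the primary OH (TBSCl, imidazole, CH2Cl2, 0 °C) to (2S)-1-[(tert-butyldimethylsilyl)oxy]but-3-en-2-ol F6. A Mitsunobu reaction with 1 (PPh3, DIAD, THF, 0 °C) engages the more acidic 4-OH and inverts the carbinol carbon to give the silyl ether F7. HF·pyridine in THF then frees 3.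

Step 5.
- **What may go wrong:**
  - The electron-rich aldehyde may react sluggishly.
  - The more reactive enal may undergo a second olefination once it has formed.
- **Fallback (sets out from 11, returns at 13):** the two carbons are added at the ester level, where the product cannot react again, and the oxidation state is adjusted afterwards. A Wittig reaction of 11 with Ph3P=CHCO2Et (toluene, 80 °C) gives the ethyl (E)-cinnamate F8. Excess i-Bu2AlH (CH2Cl2, −78 °C) gives the cinnamyl alcohol F9. MnO2 (CH2Cl2, rt) should oxidise only the allylic alcohol, giving 13.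

Further compounds
F1 | step 4 | 5-(5,5-dimethyl-1,3-dioxan-2-yl)-2-{[(2R)-1-hydroxybut-3-en-2-yl]oxy}-3-methoxyphenol | COc1cc(C2OCC(C)(C)CO2)cc(O)c1O[C@H](C=C)CO
F2 | step 4 | (3S)-7-(5,5-dimethyl-1,3-dioxan-2-yl)-3-(hydroxymethyl)-5-methoxy-2,3-dihydro-1,4-benzodioxin-2-ol | OC1Oc2cc(C3OCC(C)(C)CO3)cc(OC)c2O[C@H]1CO
F3 | step 4 | 5-bromo-1,3-dimethoxy-2-(methoxymethoxy)benzene | COCOc1c(OC)cc(Br)cc1OC
F4 | step 4 | [3,5-dimethoxy-4-(methoxymethoxy)phenyl]lithium | [Li]c1cc(OC)c(OCOC)c(OC)c1
F5 | step 4 | (2S)-1-[3,5-dimethoxy-4-(methoxymethoxy)phenyl]-2-[4-(5,5-dimethyl-1,3-dioxan-2-yl)-2-hydroxy-6-methoxyphenoxy]propane-1,3-diol | COc1cc(C2OCC(C)(C)CO2)cc(O)c1O[C@H](C(O)c1cc(OC)c(OCOC)c(OC)c1)CO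
F6 | step 1 | (2S)-1-[(tert-butyldimethylsilyl)oxy]but-3-en-2-ol | C=C[C@H](O)CO[Si](C)(C)C(C)(C)C
F7 | step 1 | 4-({(2R)-1-[(tert-butyldimethylsilyl)oxy]but-3-en-2-yl}oxy)-3-hydroxy-5-methoxybenzaldehyde | COc1cc(C=O)cc(O)c1O[C@H](C=C)CO[Si](C)(C)C(C)(C)C
F8 | step 5 | ethyl (2E)-3-[(2S,3S)-2-(4-hydroxy-3,5-dimethoxyphenyl)-3-(hydroxymethyl)-5-methoxy-2,3-dihydro-1,4-benzodioxin-7-yl]prop-2-enoate | COc1cc([C@@H]2Oc3cc(/C=C/C(=O)OCC)cc(OC)c3O[C@H]2CO)cc(OC)c1O
F9 | step 5 | (2E)-3-[(2S,3S)-2-(4-hydroxy-3,5-dimethoxyphenyl)-3-(hydroxymethyl)-5-methoxy-2,3-dihydro-1,4-benzodioxin-7-yl]prop-2-en-1-ol | COc1cc([C@@H]2Oc3cc(/C=C/CO)cc(OC)c3O[C@H]2CO)cc(OC)c1O
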